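# Proposed total synthesis of CNP0375196.1 by a rhodium-catalysed C–H annulation with a cyclopropene

## The problem

The target 22 is a 2H-chromene: a benzene ring (C4a to C8a) fused to a 2H-pyran (O1, C2, C3=C4). C6 carries an acetyl group and C7 a hydroxyl group hydrogen-bonded to it. C2 carries a methyl group and a CH2O arm esterified with (E)-ferulic acid.

C2 is the only stereocentre. It is fully substituted (O1, C3, CH3, CH2O) and has the (R) configuration. No other stereocentre can relay chirality to it, so it must come from a catalyst or from an enantiopure building block.

C2 cannot epimerise by enolisation, but it is the carbinol carbon of an allylic aryl ether. Electrocyclic opening of the pyran to an ortho-quinone methide (light, heat) or acid ionisation of O1–C2 would erase it. Every step after its creation therefore has to be mild, cool and run in the dark.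

The ferulate is a base-labile ester, a Michael acceptor and a free phenol. The aryl methyl ketone excludes hydride and organometallic reagents late in the route. The styrene-like C3=C4 and the cinnamate exclude hydrogenation. The ester is therefore attached late to the C2–CH2OH group, and the last step can only be a gentle deprotection.

The benzene ring has a resorcinol-type pattern (acetyl para to O1, hydroxyl meta to O1) that can be bought, so the real task is the pyran ring with its stereocentre.

The enabling feature is the three-carbon bridge C2–C3–C4 between O1 and C4a. Its quaternary end C2 bears CH3 and CH2O, which is the skeleton of a ring-opened 3-methyl-3-(oxymethyl)cyclopropene. C4a carries a hydrogen ortho to O1, so O1 can be fitted with an N–O group that directs C–H activation and serves as the oxidant.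

## Retrosynthesis

**Final deprotection.** The last cut removes the two phenolic O–Si bonds of the bis-silyl ester 21 to give 22. Silyl ethers are chosen for both phenols because buffered fluoride cleaves them together at 0 °C without touching the ester, the olefins or O1–C2. Benzyl ethers would need hydrogenolysis, which would reduce C3=C4 and the cinnamate. Allyl ethers would need zerovalent palladium at the last stage, which could ionise the allylic aryl ether O1–C2 and racemise C2. Acetals would need acid. The forward reaction asks only for buffering, so that the phenoxides do not attack the ester.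

**Ester bond.** The acyl C–O bond of 21 is cut to the chromene alcohol 17 and the O-silylated ferulic acid 20. Placing this cut late keeps the Michael acceptor and the base-labile ester out of every earlier step. Compound 17 has a single free hydroxyl group, so the esterification needs no chemoselectivity. Acid 20 comes from ferulic acid 18 in one operation through the bis-silyl compound 19.

**Differentiation of the two silyl ethers.** Alcohol 17 is traced back to the bis-silyl chromene 16 by cutting only the alkyl O–Si bond. A tert-butyldimethylsilyl ether on the primary oxygen and a triisopropylsilyl ether on the C7 oxygen differ in the required sense: acid removes the alkyl ether first, fluoride would remove the aryl ether first. The alternative of removing both and acylating a diol would pit the primary alcohol against the chelated phenol. The forward reaction must use acid weak enough to leave the allylic aryl ether intact.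

**Key disconnection.** Chromene 16 is cut at C4–C4a and O1–C2 into the N-aryloxyacetamide 8 and the cyclopropene 15.
- Cutting only O1–C2 would need a preformed ortho-dienyl phenol, which closes thermally and gives racemate.
- Cutting only C4–C4a would need a hindered tertiary aryl ether that is itself hard to make enantiopure.
- Cutting C3=C4 would need reagents the ketone cannot survive.
- The double cut gives two achiral fragments of similar size, each reachable in five steps. It forms the ring, both bonds and the stereocentre in one catalytic step that is redox-neutral and runs at room temperature.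
- The forward reaction must activate the C–H bond para to the silyloxy group and not the one between the two oxygens. It must open the cyclopropene so that the quaternary carbon ends up on oxygen. It must form the O1–C2 bond on the metal with control of the face.

**Aryl partner.** Compound 8 is simplified by cutting the aryl O–Si bond to phenol 7, and 7 by cutting the allyl ether from 6. The N-acetyl group and the acetimidate protection are removed on paper through the ammonium salt 5 and the O-aryl acetimidate 4. The aryl C–O bond of 4 is cut to the allyl-protected fluoroketone 2 and the oxime-type nucleophile 3; 2 comes from the fluorophenol 1.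
- The aryl C–O cut is preferred over an N–O cut because the carbon para to the acetyl group is activated for nucleophilic aromatic substitution and 1 already carries fluoride there.
- The triisopropylsilyl ether wanted in the key step cannot be carried through the substitution, since an oxygen nucleophile in a dipolar solvent would strip it from an ortho-acyl phenol.
- An acetal protecting group would release an aldehyde in the acidic unmasking of the aminooxy group, and that aldehyde would be trapped as an oxime ether.
- The allyl ether is therefore used for steps 2 and 3 and exchanged afterwards.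
- The forward sequence must keep the aminooxy ketone protonated, as in 5, until it is acetylated.

**Cyclopropene partner.** Compound 15 is traced back through the C-silylated cyclopropene 14 and the alcohol 13 to the ester 12. The two ring bonds to the quaternary carbon of 12 are cut in a [2+1] sense to the diazo ester 10 and trimethylsilylacetylene 11. Compound 10 comes from the acetoacetate 9 by diazo transfer.
- The carbenoid route places the methyl group and the one-carbon oxygenated arm on the same carbon from the start, and it runs under catalytic conditions at low temperature.
- The classical dihalocarbene, reduction and elimination sequence on a methallyl ether is no shorter and needs strong base.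
- The forward cyclopropenation must outrun β-hydride migration of the α-methyl carbenoid.
- The silicon on the alkyne keeps the intermediates non-volatile and is removed last.

## Roads not taken

Alternative 1: The benzene ring itself is cut at C4a–C5 and C6–C7.
- **Cut and key step.** The precursors are an enantiopure dihydropyran with a dienyl side chain, (R)-{[6-(2,2-bis(trimethylsilyloxy)ethenyl)-2-methyl-3,4-dihydro-2H-pyran-2-yl]methoxy}(tert-butyl)diphenylsilane A1, and the ynone but-3-yn-2-one A2. The ketene acetal diene adds to the ynone with its nucleophilic terminus (the future C4a) on the β-carbon. Loss of a silanol aromatises the adduct to the chroman (R)-1-{2-[(tert-butyldiphenylsilyloxy)methyl]-7-hydroxy-2-methylchroman-6-yl}ethan-1-one A3.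
- **Merits.** The ortho relation of acetyl and hydroxyl follows from the polarity of the partners. The C7 hydroxyl appears unprotected and chelated. The stereocentre is made early by classical means, so no step depends on untested asymmetric catalysis; in that respect this road is safer than the chosen plan.
- **Weak points.** A1 is a hydrolytically fragile bis-silyl ketene acetal at the end of a long linear sequence, and its quaternary stereocentre still needs an asymmetric step of its own. A3 is a chroman, so C3=C4 has to be introduced afterwards by benzylic dehydrogenation of an acyl-deactivated ring next to a free phenol. The primary alcohol then has to be acylated in the presence of that phenol.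
- **Comparison.** The chosen plan reaches the chromene oxidation level directly and is convergent. Against the stereochemical safety of this road it has to set the unproven enantioselectivity of step 11, for which a racemic fallback with resolution exists.

Alternative 2: The pyran is cut at C3=C4.
- **Cut and key step.** The precursor is the dialdehyde (S)-2-[4-bromo-2-formyl-5-(methoxymethoxy)phenoxy]-3-(tert-butyldiphenylsilyloxy)-2-methylpropanal A4. Its descriptor is S only because the formyl group outranks the silyloxymethyl group; the spatial arrangement is that of the target. Low-valent titanium couples the two aldehydes reductively to (R)-{[6-bromo-7-(methoxymethoxy)-2-methyl-2H-chromen-2-yl]methoxy}(tert-butyl)diphenylsilane A5.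
- **Merits.** The stereocentre is fixed before ring closure and, being quaternary, cannot epimerise next to the aldehyde. The ring olefin can only be cis. Six-membered ring closure by carbonyl coupling is favourable.
- **Weak points.** The reagent does not tolerate the acetyl group, so C6 has to carry a bromide that is converted into the methyl ketone after the key step. The ketyl of an α-aryloxy aldehyde can expel the aryloxide, which here is a good leaving group, so reductive C–O cleavage competes with coupling. The aryl bromide and the acetal are exposed to a reducing Lewis acid. The tertiary aryl ether of A4 is itself difficult to assemble. After the key step come ketone installation, acidic acetal removal on an acid-sensitive chromene, desilylation and esterification.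
- **Comparison.** This road is better than the chosen plan only in that its stereocentre does not rest on a new catalytic reaction. It is longer, needs titanium in excess and has poorer functional-group tolerance. The chosen key step is catalytic, neutral and compatible with the ketone.

Alternative 3: Only C4–C4a is cut and the O1–C2 bond is kept.
- **Cut and key step.** The precursor is the aryl propargyl ether (R)-1-{4-[(1-(4-methoxybenzyloxy)-2-methylbut-3-yn-2-yl)oxy]-2-(triisopropylsilyloxy)phenyl}ethan-1-one A6. A cationic phosphine complex of monovalent gold activates the terminal alkyne, and C4a attacks it to give (R)-1-{2-[(4-methoxybenzyloxy)methyl]-2-methyl-7-(triisopropylsilyloxy)-2H-chromen-6-yl}ethan-1-one A7.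
- **Merits.** A7 differs from 16 only in the protecting group on the primary oxygen. Gold-catalysed hydroarylation of aryl propargyl ethers is established. Unlike the thermal propargyl Claisen route it does not pass through an allene and an ortho-quinone methide, so C2 is carried through intact. In the reliability of its individual steps this is the most conservative road and is ahead of the chosen plan.
- **Weak points.** A6 must be made with retention at a tertiary propargylic carbon. Copper-catalysed propargylation of phenols goes through planar intermediates and racemises, so a hindered tertiary alkoxide would have to displace the fluoride of an arene like 2, which is activated by only one acyl group and has an enolisable ketone. The enantiopure tertiary alcohol needs an asymmetric alkynylation that must tell CH3 from CH2O, the same discrimination problem in another reaction. The acyl-deactivated ring is a poor nucleophile, and the gold catalyst may divert into the sigmatropic pathway. The benzyl-type ether must later be removed oxidatively next to an electron-rich chromene.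
- **Comparison.** This road is safer step by step but longer and more linear. The chosen plan sets the same stereocentre catalytically from two achiral fragments. It has to set the unproven enantioinduction of step 11 against the reliability of the gold step.

Key step: step 11

## Route

Remark on the chemistry: the sense of induction of the chiral rhodium catalyst cannot be predicted with confidence; the route is written for the ligand enantiomer that gives the (R)-chromene. Cpx denotes a cyclopentadienyl ring fused through two CH2 groups to the 2,2'-positions of 3,3'-dimethoxy-1,1'-binaphthyl.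

Remark on the chemistry: compounds 12, 13 and 14 are chiral but racemic; their stereocentre disappears in 15, which has a mirror plane.

Step 1
Reactants: 1 4'-fluoro-2'-hydroxyacetophenone
Product: 2 1-[4-fluoro-2-(prop-2-en-1-yloxy)phenyl]ethan-1-one
Conditions: allyl bromide, K2CO3, DMF, 50 °C
Reagents that add atoms: allyl bromide, C=CCBr
Why: Williamson etherification of the chelated phenol. The allyl ether survives the oxygen nucleophile of step 2 and the aqueous acid of step 3 and releases no carbonyl compound when it is removed, whereas a silyl ether would be cleaved in step 2 and an acetal would give an aldehyde in step 3.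

Step 2
Reactants: 2 1-[4-fluoro-2-(prop-2-en-1-yloxy)phenyl]ethan-1-one; 3 ethyl (1E)-N-hydroxyethanimidate (ethyl N-hydroxyacetimidate)
Product: 4 ethyl (1E)-N-[4-acetyl-3-(prop-2-en-1-yloxy)phenoxy]ethanimidate
Conditions: 3, KOtBu (1.0 equiv to 3), DMF, 0 °C; then 2, 0 °C → rt
Reagents that add atoms: none
Why: Nucleophilic aromatic substitution: the fluoride para to the acetyl group is displaced by the α-effect oximate oxygen through a Meisenheimer intermediate. The oximate is formed first with one equivalent of base so that no free alkoxide is left to enolise the methyl ketone.

Step 3
Reactants: 4 ethyl (1E)-N-[4-acetyl-3-(prop-2-en-1-yloxy)phenoxy]ethanimidate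
Product: 6 N-[4-acetyl-3-(prop-2-en-1-yloxy)phenoxy]acetamide, via O-arylhydroxylammonium chloride 5 (not isolated)
Conditions: 6 M HCl (aq), 1,4-dioxane, 0 °C; then NaHCO3, Ac2O, EtOAc/H2O, 0 °C
Reagents that add atoms: acetic anhydride, CC(=O)OC(C)=O; hydrogen chloride, Cl (chloride ion of 5 only)
Why: Acid hydrolysis of the O-aryl acetohydroximate gives the salt 5, in which the nitrogen is protonated and cannot condense with the ketone of a second molecule. Schotten–Baumann N-acetylation in a buffered two-phase system then captures the amine as it is set free; the allyl ether and the ketone are inert to both stages.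

Step 4
Reactants: 6 N-[4-acetyl-3-(prop-2-en-1-yloxy)phenoxy]acetamide
Product: 7 N-(4-acetyl-3-hydroxyphenoxy)acetamide
Conditions: Pd(PPh3)4 (3 mol%), morpholine (5 equiv), THF, rt
Reagents that add atoms: none
Why: Tsuji–Trost deallylation: zerovalent palladium ionises the aryl allyl ether, and the allylpalladium cation is intercepted by the large excess of morpholine before the weakly nucleophilic hydroxamate nitrogen can compete. The conditions are neutral and leave the N–O bond and the ketone alone.

Step 5
Reactants: 7 N-(4-acetyl-3-hydroxyphenoxy)acetamide
Product: 8 N-[4-acetyl-3-(triisopropylsilyloxy)phenoxy]acetamide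
Conditions: TIPSCl (1.3 equiv), imidazole, DMF, rt; aq. NaHCO3 work-up
Reagents that add atoms: chlorotriisopropylsilane, CC(C)[Si](Cl)(C(C)C)C(C)C
Why: Imidazole-mediated silylation of the phenol; any silyl imidate formed on the hydroxamate is hydrolysed on aqueous work-up. The bulky aryl silyl ether later shields the C–H bond between the two oxygens and is removed by fluoride in the last step.

Step 6
Reactants: 9 methyl 2-methyl-3-oxobutanoate (methyl 2-methylacetoacetate)
Product: 10 methyl 2-diazopropanoate
Conditions: 4-acetamidobenzenesulfonyl azide, DBU, MeCN, 0 °C → rt
Reagents that add atoms: 4-acetamidobenzenesulfonyl azide, CC(=O)Nc1ccc(S(=O)(=O)N=[N+]=[N-])cc1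
Why: Regitz deacylative diazo transfer: the enolate of the 2-substituted acetoacetate adds to the sulfonyl azide, and the adduct fragments with transfer of the acetyl group to the sulfonamide nitrogen. The volatile diazo ester is used as a solution.

Step 7
Reactants: 10 methyl 2-diazopropanoate; 11 ethynyltrimethylsilane (trimethylsilylacetylene)
Product: 12 methyl 1-methyl-2-(trimethylsilyl)cycloprop-2-ene-1-carboxylate (racemic)
Conditions: Rh2(OPiv)4 (0.5 mol%), 11 (3 equiv), CH2Cl2, −78 °C, slow addition of 10, then → rt
Reagents that add atoms: none
Why: Rhodium carbenoid [2+1] cycloaddition to a terminal alkyne (cyclopropenation). The bulky pivalate ligands and the low temperature suppress β-hydride migration of the α-methyl carbenoid, and the silyl group makes the alkyne easy to handle and the product non-volatile.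

Step 8
Reactants: 12 methyl 1-methyl-2-(trimethylsilyl)cycloprop-2-ene-1-carboxylate
Product: 13 [1-methyl-2-(trimethylsilyl)cycloprop-2-en-1-yl]methanol (racemic)
Conditions: i-Bu2AlH (2.2 equiv), CH2Cl2, −78 °C; aq. potassium sodium tartrate
Reagents that add atoms: none
Why: Reduction of the ester to the primary alcohol with i-Bu2AlH at low temperature. This avoids the alkoxide-directed hydrometalation of the strained double bond that LiAlH4 can cause.

Step 9
Reactants: 13 [1-methyl-2-(trimethylsilyl)cycloprop-2-en-1-yl]methanol
Product: 14 tert-butyldimethyl{[1-methyl-2-(trimethylsilyl)cycloprop-2-en-1-yl]methoxy}silane (racemic)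
Conditions: TBSCl, imidazole, CH2Cl2, 0 °C → rt
Reagents that add atoms: tert-butylchlorodimethylsilane, CC(C)(C)[Si](C)(C)Cl
Why: Standard silylation of a primary alcohol. It is done before the C-desilylation so that the cyclopropene stays non-volatile.

Step 10
Reactants: 14 tert-butyldimethyl{[1-methyl-2-(trimethylsilyl)cycloprop-2-en-1-yl]methoxy}silane
Product: 15 tert-butyldimethyl[(1-methylcycloprop-2-en-1-yl)methoxy]silane
Conditions: K2CO3 (0.3 equiv), MeOH, 0 °C → rt; concentrate cold
Reagents that add atoms: none
Why: Protodesilylation: methoxide attacks the silicon on the cyclopropene sp2 carbon, whose high s-character makes the carbanion a leaving group comparable to an acetylide, as in the cleavage of alkynylsilanes. The alkyl silyl ether is not affected, and the product is achiral.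

Step 11
Reactants: 8 N-[4-acetyl-3-(triisopropylsilyloxy)phenoxy]acetamide; 15 tert-butyldimethyl[(1-methylcycloprop-2-en-1-yl)methoxy]silane
Product: 16 (R)-1-{2-[(tert-butyldimethylsilyloxy)methyl]-2-methyl-7-(triisopropylsilyloxy)-2H-chromen-6-yl}ethan-1-one
Conditions: CpxRh(C2H4)2 (5 mol%, the antipode that furnishes (R)-16), (PhCO2)2 (5 mol%), CsOAc (25 mol%), 15 (1.3 equiv), MeOH, 0 °C → rt, dark
Reagents that add atoms: none
Why: Proposed new method: the peroxide oxidises the monovalent rhodium precatalyst to a chiral cyclopentadienyl carboxylate of trivalent rhodium, the amide nitrogen of 8 binds to it, and concerted metalation–deprotonation of the less hindered ortho C–H bond (the future C4a–H) gives a five-membered rhodacycle. The strained alkene of 15 inserts into the aryl–rhodium bond, which forms C4–C4a, and β-carbon elimination opens the three-membered ring to a rhodium allyl whose fully substituted terminus is the future C2. Bond formation between the phenolic oxygen and that terminus, with cleavage of the N–O bond as internal oxidant, releases 16 and, after protonation, acetamide and the trivalent rhodium carboxylate. The closest known reaction type is the [Cp*RhCl2]2-catalysed C–H activation and [3+3] annulation of N-aryloxyacetamides with 3,3-disubstituted cyclopropenes to racemic 2,2-disubstituted 2H-chromenes; replacing Cp* by a chiral cyclopentadienyl ligand to make it enantioselective is new. The 2H-pyran ring closes as a six-membered ring by O1–C2 bond formation inside the coordination sphere of rhodium, after the carbon–carbon bond has been made by migratory insertion. The C2 stereocentre is under catalyst control by the binaphthyl-fused ligand alone, either when the aryl group is delivered to one of the two enantiotopic olefinic carbons of 15 or, if the allyl intermediate equilibrates, when one face of its disubstituted terminus is engaged by oxygen. This requires ring closure on the metal, because dissociation to a free ortho-quinone methide and thermal oxa-6π closure would give racemate; low temperature, darkness and the carboxylate cocatalyst are chosen for that reason. Site selectivity between the two ortho C–H bonds comes from the triisopropylsilyl ether, which blocks the position between the two oxygens, and the neutral ketone is a far weaker directing group than the anionic amidate.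

Step 12
Reactants: 16 (R)-1-{2-[(tert-butyldimethylsilyloxy)methyl]-2-methyl-7-(triisopropylsilyloxy)-2H-chromen-6-yl}ethan-1-one
Product: 17 (R)-1-[2-(hydroxymethyl)-2-methyl-7-(triisopropylsilyloxy)-2H-chromen-6-yl]ethan-1-one
Conditions: camphorsulfonic acid (10 mol%), MeOH/CH2Cl2 (1:1), 0 °C, dark
Reagents that add atoms: none
Why: Acid-catalysed methanolysis of a primary alkyl silyl ether. Under acid the alkyl tert-butyldimethylsilyl ether is cleaved much faster than the hindered aryl triisopropylsilyl ether, the reverse of the order under fluoride, so the phenol stays masked for the esterification.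

Step 13
Reactants: 18 ferulic acid, (E)-3-(4-hydroxy-3-methoxyphenyl)prop-2-enoic acid
Product: 20 (E)-3-[4-(tert-butyldimethylsilyloxy)-3-methoxyphenyl]prop-2-enoic acid, via bis-silylated ferulate 19 (not isolated)
Conditions: TBSCl (2.3 equiv), imidazole, DMF, rt; then AcOH/THF/H2O (3:1:1), rt
Reagents that add atoms: tert-butylchlorodimethylsilane, CC(C)(C)[Si](C)(C)Cl
Why: Silylation of both acidic hydroxyl groups, then selective hydrolysis of the silyl ester. The silyl ester is far more labile than the aryl silyl ether in aqueous acetic acid.

Step 14
Reactants: 17 (R)-1-[2-(hydroxymethyl)-2-methyl-7-(triisopropylsilyloxy)-2H-chromen-6-yl]ethan-1-one; 20 (E)-3-[4-(tert-butyldimethylsilyloxy)-3-methoxyphenyl]prop-2-enoic acid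
Product: 21 [(R)-6-acetyl-2-methyl-7-(triisopropylsilyloxy)-2H-chromen-2-yl]methyl (E)-3-[4-(tert-butyldimethylsilyloxy)-3-methoxyphenyl]prop-2-enoate
Conditions: EDC·HCl (1.5 equiv), DMAP (0.2 equiv), 20 (1.3 equiv), CH2Cl2, 0 °C → rt, dark
Reagents that add atoms: none
Why: Steglich esterification: carbodiimide activation of the acid and acyl transfer by DMAP to the only free hydroxyl group. C2 is not involved and the conditions are neutral.

Step 15
Reactants: 21 [(R)-6-acetyl-2-methyl-7-(triisopropylsilyloxy)-2H-chromen-2-yl]methyl (E)-3-[4-(tert-butyldimethylsilyloxy)-3-methoxyphenyl]prop-2-enoate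
Product: 22 [(R)-6-acetyl-7-hydroxy-2-methyl-2H-chromen-2-yl]methyl (E)-3-(4-hydroxy-3-methoxyphenyl)prop-2-enoate (CNP0375196.1)
Conditions: Bu4NF (2.4 equiv), AcOH (2.6 equiv), THF, 0 °C, dark
Reagents that add atoms: none
Why: Fluoride cleaves both aryl silyl ethers through pentacoordinate silicates. Acetic acid protonates the phenoxides as they form so that the ferulate ester is not attacked; the stereocentre and both olefins are untouched.

## Compound list

1 | 4'-fluoro-2'-hydroxyacetophenone | CC(=O)c1ccc(F)cc1O | starting material
2 | 1-[4-fluoro-2-(prop-2-en-1-yloxy)phenyl]ethan-1-one | CC(=O)c1ccc(F)cc1OCC=C | intermediate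
3 | ethyl (1E)-N-hydroxyethanimidate | CCO/C(C)=N/O | starting material
4 | ethyl (1E)-N-[4-acetyl-3-(prop-2-en-1-yloxy)phenoxy]ethanimidate | CCO/C(C)=N/Oc1ccc(C(C)=O)c(OCC=C)c1 | intermediate
5 | O-[4-acetyl-3-(prop-2-en-1-yloxy)phenyl]hydroxylammonium chloride (not isolated) | CC(=O)c1ccc(O[NH3+])cc1OCC=C.[Cl-] | intermediate
6 | N-[4-acetyl-3-(prop-2-en-1-yloxy)phenoxy]acetamide | CC(=O)NOc1ccc(C(C)=O)c(OCC=C)c1 | intermediate
7 | N-(4-acetyl-3-hydroxyphenoxy)acetamide | CC(=O)NOc1ccc(C(C)=O)c(O)c1 | intermediate
8 | N-[4-acetyl-3-(triisopropylsilyloxy)phenoxy]acetamide | CC(=O)NOc1ccc(C(C)=O)c(O[Si](C(C)C)(C(C)C)C(C)C)c1 | intermediate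
9 | methyl 2-methyl-3-oxobutanoate | CC(=O)C(C)C(=O)OC | starting material
10 | methyl 2-diazopropanoate | COC(=O)C(C)=[N+]=[N-] | intermediate
11 | ethynyltrimethylsilane | C#C[Si](C)(C)C | starting material
12 | methyl 1-methyl-2-(trimethylsilyl)cycloprop-2-ene-1-carboxylate (racemic) | COC(=O)C1(C)C=C1[Si](C)(C)C | intermediate
13 | [1-methyl-2-(trimethylsilyl)cycloprop-2-en-1-yl]methanol (racemic) | CC1(CO)C=C1[Si](C)(C)C | intermediate
14 | tert-butyldimethyl{[1-methyl-2-(trimethylsilyl)cycloprop-2-en-1-yl]methoxy}silane (racemic) | CC1(CO[Si](C)(C)C(C)(C)C)C=C1[Si](C)(C)C | intermediate
15 | tert-butyldimethyl[(1-methylcycloprop-2-en-1-yl)methoxy]silane | CC1(CO[Si](C)(C)C(C)(C)C)C=C1 | intermediate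
16 | (R)-1-{2-[(tert-butyldimethylsilyloxy)methyl]-2-methyl-7-(triisopropylsilyloxy)-2H-chromen-6-yl}ethan-1-one | CC(C)(C)[Si](C)(C)OC[C@@]1(C)C=Cc2cc(C(C)=O)c(O[Si](C(C)C)(C(C)C)C(C)C)cc2O1 | intermediate
17 | (R)-1-[2-(hydroxymethyl)-2-methyl-7-(triisopropylsilyloxy)-2H-chromen-6-yl]ethan-1-one | OC[C@@]1(C)C=Cc2cc(C(C)=O)c(O[Si](C(C)C)(C(C)C)C(C)C)cc2O1 | intermediate
18 | ferulic acid, (E)-3-(4-hydroxy-3-methoxyphenyl)prop-2-enoic acid | COc1cc(/C=C/C(=O)O)ccc1O | starting material
19 | tert-butyldimethylsilyl (E)-3-[4-(tert-butyldimethylsilyloxy)-3-methoxyphenyl]prop-2-enoate (not isolated) | COc1cc(/C=C/C(=O)O[Si](C)(C)C(C)(C)C)ccc1O[Si](C)(C)C(C)(C)C | intermediate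
20 | (E)-3-[4-(tert-butyldimethylsilyloxy)-3-methoxyphenyl]prop-2-enoic acid | COc1cc(/C=C/C(=O)O)ccc1O[Si](C)(C)C(C)(C)C | intermediate
21 | [(R)-6-acetyl-2-methyl-7-(triisopropylsilyloxy)-2H-chromen-2-yl]methyl (E)-3-[4-(tert-butyldimethylsilyloxy)-3-methoxyphenyl]prop-2-enoate | COc1cc(/C=C/C(=O)OC[C@@]2(C)C=Cc3cc(C(C)=O)c(O[Si](C(C)C)(C(C)C)C(C)C)cc3O2)ccc1O[Si](C)(C)C(C)(C)C | intermediate
22 | [(R)-6-acetyl-7-hydroxy-2-methyl-2H-chromen-2-yl]methyl (E)-3-(4-hydroxy-3-methoxyphenyl)prop-2-enoate | COc1cc(/C=C/C(=O)OC[C@@]2(C)C=Cc3cc(C(C)=O)c(O)cc3O2)ccc1O | target

## Step count and least certain steps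

Total: 15 steps. Longest linear sequence: 9 steps (steps 1–5, 11, 12, 14, 15); the cyclopropene branch (steps 6–10, 11, 12, 14, 15) is of equal length.

**Step 11 (key step, proposed new method).**
- What may go wrong: poor facial discrimination at the allyl terminus. The ligand may not tell CH3 from CH2OSi well enough, or ring closure may escape from the metal through dissociation to the ortho-quinone methide and thermal closure, which is a racemic background path. The bulkier chiral catalyst may also turn over slowly on this trisubstituted arene.
- Fallback, known chemistry throughout: it sets out from 8 and 15 and returns to the route at 17. The annulation is run with [Cp*RhCl2]2 and CsOAc in MeOH at room temperature to give racemic 1-{2-[(tert-butyldimethylsilyloxy)methyl]-2-methyl-7-(triisopropylsilyloxy)-2H-chromen-6-yl}ethan-1-one F1. Acid methanolysis as in step 12 gives racemic 1-[2-(hydroxymethyl)-2-methyl-7-(triisopropylsilyloxy)-2H-chromen-6-yl]ethan-1-one F2. Preparative chromatography of this alcohol on a polysaccharide chiral stationary phase then gives 17 and its enantiomer (S)-1-[2-(hydroxymethyl)-2-methyl-7-(triisopropylsilyloxy)-2H-chromen-6-yl]ethan-1-one F3, which is set aside.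

**Step 3.**
- What may go wrong: oligomerisation by oxime-ether formation between the aminooxy group of one molecule and the aryl ketone of another, in the interval between neutralisation and acetylation.
- Fallback: it sets out from 2 and returns at 6, and the free aminooxy ketone never exists. Fluoride 2 is substituted with the potassium salt of tert-butyl N-hydroxycarbamate in DMF to give tert-butyl N-[4-acetyl-3-(prop-2-en-1-yloxy)phenoxy]carbamate F4. The nitrogen is acetylated with Ac2O and DMAP to tert-butyl N-acetyl-N-[4-acetyl-3-(prop-2-en-1-yloxy)phenoxy]carbamate F5. Trifluoroacetic acid in CH2Cl2 at 0 °C removes the tert-butoxycarbonyl group and leaves 6.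

**Step 12.**
- What may go wrong: erosion of enantiopurity or loss of material through acid. Protonation at O1 can start ionisation of the allylic O1–C2 bond, and methanol can add across the electron-rich C3=C4; the aryl silyl ether may also be partly lost.
- Fallback: it sets out from 16 and returns at 22 without any acid. Buffered Bu4NF removes both silyl groups to give (R)-1-[7-hydroxy-2-(hydroxymethyl)-2-methyl-2H-chromen-6-yl]ethan-1-one F6. The primary alcohol is esterified with 20 by carbodiimide and DMAP, with the acid as the limiting component at 0 °C; this relies on the much lower nucleophilicity of the phenol chelated to the ketone. The product is [(R)-6-acetyl-7-hydroxy-2-methyl-2H-chromen-2-yl]methyl (E)-3-[4-(tert-butyldimethylsilyloxy)-3-methoxyphenyl]prop-2-enoate F7, and buffered fluoride as in step 15 gives 22.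

**Step 10.**
- What may go wrong: incomplete protodesilylation, because the silane lacks the activating ester of the usual substrates, and loss of the volatile, strained product by evaporation or ene dimerisation during isolation.
- Fallback: it sets out from 13 and returns at 15, reversing the order of the two operations. The free alcohol 13 is C-desilylated with Bu4NF in THF at 0 °C, where the alkoxide assists, to give (1-methylcycloprop-2-en-1-yl)methanol F8. This is kept in solution and silylated directly with TBSCl and imidazole to 15.

## Further compounds

F1 | step 11 | racemic 1-{2-[(tert-butyldimethylsilyloxy)methyl]-2-methyl-7-(triisopropylsilyloxy)-2H-chromen-6-yl}ethan-1-one | CC(C)(C)[Si](C)(C)OCC1(C)C=Cc2cc(C(C)=O)c(O[Si](C(C)C)(C(C)C)C(C)C)cc2O1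
F2 | step 11 | racemic 1-[2-(hydroxymethyl)-2-methyl-7-(triisopropylsilyloxy)-2H-chromen-6-yl]ethan-1-one | OCC1(C)C=Cc2cc(C(C)=O)c(O[Si](C(C)C)(C(C)C)C(C)C)cc2O1
F3 | step 11 | (S)-1-[2-(hydroxymethyl)-2-methyl-7-(triisopropylsilyloxy)-2H-chromen-6-yl]ethan-1-one | OC[C@]1(C)C=Cc2cc(C(C)=O)c(O[Si](C(C)C)(C(C)C)C(C)C)cc2O1
F4 | step 3 | tert-butyl N-[4-acetyl-3-(prop-2-en-1-yloxy)phenoxy]carbamate | CC(=O)c1ccc(ONC(=O)OC(C)(C)C)cc1OCC=C
F5 | step 3 | tert-butyl N-acetyl-N-[4-acetyl-3-(prop-2-en-1-yloxy)phenoxy]carbamate | CC(=O)N(Oc1ccc(C(C)=O)c(OCC=C)c1)C(=O)OC(C)(C)C
F6 | step 12 | (R)-1-[7-hydroxy-2-(hydroxymethyl)-2-methyl-2H-chromen-6-yl]ethan-1-one | OC[C@@]1(C)C=Cc2cc(C(C)=O)c(O)cc2O1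
F7 | step 12 | [(R)-6-acetyl-7-hydroxy-2-methyl-2H-chromen-2-yl]methyl (E)-3-[4-(tert-butyldimethylsilyloxy)-3-methoxyphenyl]prop-2-enoate | COc1cc(/C=C/C(=O)OC[C@@]2(C)C=Cc3cc(C(C)=O)c(O)cc3O2)ccc1O[Si](C)(C)C(C)(C)C
F8 | step 10 | (1-methylcycloprop-2-en-1-yl)methanol | CC1(CO)C=C1
A1 | alternative 1 | (R)-{[6-(2,2-bis(trimethylsilyloxy)ethenyl)-2-methyl-3,4-dihydro-2H-pyran-2-yl]methoxy}(tert-butyl)diphenylsilane | CC(C)(C)[Si](c1ccccc1)(c1ccccc1)OC[C@@]1(C)CCC=C(C=C(O[Si](C)(C)C)O[Si](C)(C)C)O1
A2 | alternative 1 | but-3-yn-2-one | CC(=O)C#C
A3 | alternative 1 | (R)-1-{2-[(tert-butyldiphenylsilyloxy)methyl]-7-hydroxy-2-methylchroman-6-yl}ethan-1-one | CC(C)(C)[Si](c1ccccc1)(c1ccccc1)OC[C@@]1(C)CCc2cc(C(C)=O)c(O)cc2O1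
A4 | alternative 2 | (S)-2-[4-bromo-2-formyl-5-(methoxymethoxy)phenoxy]-3-(tert-butyldiphenylsilyloxy)-2-methylpropanal | CC(C)(C)[Si](c1ccccc1)(c1ccccc1)OC[C@@](C)(C=O)Oc1cc(OCOC)c(Br)cc1C=O
A5 | alternative 2 | (R)-{[6-bromo-7-(methoxymethoxy)-2-methyl-2H-chromen-2-yl]methoxy}(tert-butyl)diphenylsilane | CC(C)(C)[Si](c1ccccc1)(c1ccccc1)OC[C@@]1(C)C=Cc2cc(Br)c(OCOC)cc2O1
A6 | alternative 3 | (R)-1-{4-[(1-(4-methoxybenzyloxy)-2-methylbut-3-yn-2-yl)oxy]-2-(triisopropylsilyloxy)phenyl}ethan-1-one | COc1ccc(COC[C@@](C)(C#C)Oc2ccc(C(C)=O)c(O[Si](C(C)C)(C(C)C)C(C)C)c2)cc1
A7 | alternative 3 | (R)-1-{2-[(4-methoxybenzyloxy)methyl]-2-methyl-7-(triisopropylsilyloxy)-2H-chromen-6-yl}ethan-1-one | COc1ccc(COC[C@@]2(C)C=Cc3cc(C(C)=O)c(O[Si](C(C)C)(C(C)C)C(C)C)cc3O2)cc1
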